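I began with the amounts: the north-east run held 0.200 M of Z against 0.00400 M of J, and X levelled off short of that Z.

| flask | Z | Q | J | time |
|---|---|---|---|---|
| north-east | 0.200 M | 0.600 M | 0.00400 M |  |
| east | 0.0800 M | 0.480 M | 0.00400 M |  |
| west | 0.100 M | 0.600 M | 0.00400 M |  |
| north | 0.200 M | 0.600 M | 0.00600 M |  |
| south | 0.0310 M | 0.600 M | 0.00400 M | 140 min |

- north-east run (time / min: [X] / M): 5.0: 0.026; 15: 0.037; 29: 0.037; 46: 0.050; 66: 0.044; 88: 0.045; 110: 0.049; 140: 0.044
- east run (time / min: [X] / M): 5.0: 0.011; 15: 0.018; 29: 0.020; 46: 0.032; 66: 0.031; 88: 0.029; 110: 0.024; 140: 0.024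
- west run (time / min: [X] / M): 5.0: 0.013; 15: 0.025; 29: 0.030; 46: 0.032; 66: 0.028; 88: 0.030; 110: 0.029; 140: 0.031
- north run (time / min: [X] / M): 5.0: 0.030; 15: 0.050; 29: 0.059; 46: 0.058; 66: 0.063; 88: 0.063; 110: 0.065; 140: 0.067

(readings scatter by 0.003 M)

- the power of [Z] that the first rate follows, about the charge of the north-east run; measure it at two percent of Z made into X (one fixed amount of X, the same in the runs compared)
- the power of [J] that the first rate follows, about the charge of the north-east run; measure it at two percent of Z made into X
- X in the south run at 140 min, as a share of the Z charged

- Overall: Z + Q -> X, with J as catalyst.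
- Constant volume, constant temperature.
- What is held in complexes is read along with the free species.
- "The second partner" is Q.
- An order is taken over about fifteen percent of the charge, up and down.

I folded the charges into one number, the catalyst loading, [J]/[Z] at the start, which says how much catalyst stands behind each Z charged. It was 0.0200 in the north-east run, 0.0400 in the west run and 0.0300 in the north run; the south run's loading was 0.129. Averaging the readings from 66 min on gave the share of Z found as X:

north-east 22.7%; west 29.5%; north 32.2%

The share stood higher in the west run and in the north run than in the north-east run, so I took its power along each route from the north-east run: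

by lowering [Z], to the west run: 0.375
by raising [J], to the north run: 0.861

One number was not enough: the [J] route gave more than the [Z] route, by 0.486, against a scatter of about 0.0874 on the [Z] power. The south run has the [Q] and [J] of the west run and less Z, so I followed the [Z] power, beyond the loadings tried:

south share = 29.5% × (0.100 M / 0.0310 M)^0.375 = 45.8%

For the orders, the readings at 5.0 min gave 1.00 in [Z], with a scatter of about 0.372, which I kept as a rough reading. For [J] the readings at that time gave 0.353, with a scatter of about 0.377, so I took 0.861 as a stand-in.

The forecast gave 0.5 in [Z], 1.05 in [J] and 37%, reasoning “so the catalyst is dying, not reaching equilibrium”. My share was higher.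

The south run gave 49.1%; about the north-east charge, the orders were 0.91 in [Z] and 1.2 in [J].

    J + Z ⇌ JZ (21.06 M⁻¹ min⁻¹, 6.120 min⁻¹)
    JZ + Q → X + J (25.38 M⁻¹ min⁻¹)
    2 Z → Ky (0.5604 M⁻¹ min⁻¹)
    2 Q → Yx (0.4134 M⁻¹ min⁻¹)

The west run made X at 0.51 of the north-east rate, both at the same amount of X, with a Z charge 0.500 of the north-east one. Z lost to Ky over Z made into X, at the start, is a factor reckoned from the charge, divided by the loading. That ratio was 0.596 in the south run and 2.98 in the north run, where the X made came to a quarter of the Z charged at 13.8 min.

(The readings were computed for substances that don't exist; noise was put on by code.)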